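Each listed step that touches partner uses one of it, so partner charged equals partner left plus quenched reagent plus both products.

| flask | left-handed substrate | right-handed substrate | partner | protic impurity | free catalyst | temperature | remark | time |
|---|---|---|---|---|---|---|---|---|
| elm | 0.050 M | 0.050 M | 0.075 M | 0.50 mM | 1.2 mM | 20 °C | run made earlier |  |
| larch | 0.050 M | 0.050 M | 0.075 M | 0.75 mM | 1.2 mM | 38 °C | run made earlier |  |
| ash | 0.050 M | 0.050 M | 0.075 M | 1 mM | 1.8 mM | 20 °C | run made earlier |  |
| theta | 0.050 M | 0.050 M | 0.0750 M | 1.00 mM | 1.2 mM | 25 °C |  | 4.0 h |
| delta | 0.050 M | 0.050 M | 0.0750 M | 1.00 mM | 1.2 mM | 50 °C |  | 4.0 h |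

- elm (time / h: left-handed product / %, right-handed product / %): 0.417: 44.7, 25.2; 1.00: 46.1, 27.8; 2.00: 47.0, 27.8; 3.00: 46.3, 27.8
- larch (time / min: left-handed product / %, right-handed product / %): 12.0: 43.6, 25.5; 30.0: 45.9, 28.3; 60.0: 46.2, 28.8; 90.0: 46.0, 27.7
- ash (time / h: left-handed product / %, right-handed product / %): 0.417: 45.0, 26.5; 1.00: 45.3, 27.7; 2.00: 46.6, 28.4; 3.00: 46.2, 29.0

(each reading ± 0.3 percentage points)

- the best flask by share of left-handed product in all that became left-handed product or right-handed product; "all alike" if 1.5 percentage points covers them all (theta / delta / all alike)
- share of left-handed product in all that became left-handed product or right-handed product, theta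
- share of left-handed product in all that became left-handed product or right-handed product, delta

- free catalyst is single-handed; left-handed substrate and right-handed substrate are mirror images of each other, charged as a racemate, each of them at the stated concentration
- steps thought possible: partner + protic impurity -> quenched reagent; partner + free catalyst + left-handed substrate -> free catalyst + left-handed product; 2 free catalyst -> spent catalyst; partner + free catalyst + right-handed substrate -> free catalyst + right-handed product

For theta and delta I fold that balance into one number, partner charged over both substrates charged together:

0.750

I call this the reach: the fraction of the racemate that partner can carry into product, less at most 0.0100 if the protic impurity takes its full charge. It is less than one, so partner is the limiting reagent and substrate must remain.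

The earlier runs have the same reach, and their last readings total 74.1% in elm, 73.7% in larch and 75.2% in ash. The elm readings already total 73.9% after 1.00 h, sooner than the 4.0 h allowed, so I expect theta and delta to reach their ceiling within that time.

But one number gives the total, not the split. For that I read the left-handed share at the last readings:

elm 62.5%, larch 62.4%, ash 61.4%

Elm and larch, at 20 °C and 38 °C, differ less than elm and ash, both at 20 °C, so I read no temperature trend and commit to the mean of elm, larch and ash, 62.1%, for both theta and delta.

The forecast differs slightly, giving 62.2% (61.7% to 62.7%) for theta and 61.7% (60.8% to 62.8%) for delta, hence all alike, and it states: “Partner is therefore limiting, and the product split is set by kinetic resolution.”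

The flasks give 62.0% in theta and 61.3% in delta, so the verdict is all alike.

    partner + protic impurity → quenched reagent (k = 5.30 /M/min, Ea = 71.0 kJ/mol)
    partner + free catalyst + left-handed substrate → free catalyst + left-handed product (k = 17000 /M²/min, Ea = 38.0 kJ/mol)
    2 free catalyst → spent catalyst (k = 41.0 /M/min, Ea = 67.0 kJ/mol)
    partner + free catalyst + right-handed substrate → free catalyst + right-handed product (k = 6000 /M²/min, Ea = 41.0 kJ/mol)
    (constants at 50 °C)

In theta at 0.0301 h, the half-life of partner by the left-handed step is 0.071 h, far shorter than the 4.0 h allowed. After 4.00 h, partner stands at 0.010% of its charge while free catalyst stands at 25.5%, and the products make 74.8% of the substrates charged, against a reach of 0.750. A neighbour of theta charged with 0.019 M of partner has a reach of 0.190, and after 4.00 h its products make 19.0%.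

The data stem from a simulated flask with made-up constants; the scatter is artificial.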